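Labels (daucane numbering): ring A = C1(C15H3)–C2–C3–C4(iPr)–C5(OH). Ring B = C1–C5–C6–C7–C8(C14H3)=C9–C10(O-anisoyl). α is the face that carries C15.
Cuts, in retrosynthetic order: the ester C–O; C5–O and C6–H (back to a C5=C6 alkene); C7–H (back to a C7–O–C10 ether bridge); then C10–C1 and C6–C7 of ring B in one event.
Enabling feature: C8=C9 and the latent C5=C6 flank C7H2, so ring B is a masked cyclohepta-1,4-diene. Its C10–C1 bond, which joins two adjacent stereocentres, is the σ-bond made by a strain-releasing cis-divinylcyclopropane Cope shift. O–C10=C9–C8(CH3)=C7 is 3-methylfuran, and C6–C5=C1 is a cyclopentenylcarbene.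
Forward: ring A comes first, by ring contraction of (S)-limonene (three steps). The aldehyde becomes a sulfonylhydrazone, and carbene transfer to 3-methylfuran followed by the Cope shift closes ring B last. Bridge opening, anisoylation, iodo-acyloxylation and deiodination finish the route.
Stereochemistry: C4 comes from (S)-limonene. C1 and C10 come from carbene attack anti to the isopropyl group, relayed through the boat Cope transition state. C5 comes from an anti addition in which the α-anisoate on C10 delivers the oxygen.

Key step: step 5

Assumption: 2-(trifluoromethyl)benzenesulfonohydrazide 6 is taken as a catalogue reagent; otherwise it costs one extra step from the sulfonyl chloride and hydrazine hydrate.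

Step 1
Reactants: 1 (S)-(−)-limonene
Product: 2 (S)-4-isopropyl-1-methylcyclohex-1-ene
Conditions: H2 (1 atm), RhCl(PPh3)3 (cat.), toluene/EtOH, rt, stopped after one equivalent of H2
Reagents that add atoms: none
Why: Chemoselective homogeneous (Wilkinson) hydrogenation, in which the 1,1-disubstituted isopropenyl alkene binds to rhodium far better than the trisubstituted ring alkene and the stereocentre (later C4) is not touched.

Step 2
Reactants: 2 (S)-4-isopropyl-1-methylcyclohex-1-ene
Product: 4 (S)-3-isopropyl-6-oxoheptanal, via ozonide 3 (not isolated)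
Conditions: O3, CH2Cl2, −78 °C; then Me2S, −78 °C to rt
Reagents that add atoms: ozone, [O-][O+]=O
Why: Ozonolysis (Criegee mechanism) with reductive work-up cleaves the only alkene to the keto aldehyde, and the stereocentre is β to the new aldehyde and cannot enolise.

Step 3
Reactants: 4 (S)-3-isopropyl-6-oxoheptanal
Product: 5 (R)-5-isopropyl-2-methylcyclopent-1-ene-1-carbaldehyde
Conditions: piperidine (cat.), AcOH (cat.), toluene, reflux, Dean–Stark
Reagents that add atoms: none
Why: Enamine-mediated intramolecular aldol condensation (5-enolexo closure of ring A), in which the aldehyde enamine attacks the methyl ketone to give the tetrasubstituted enal with C6, C5, C1, C15 and C4 in place; the descriptor changes from S to R only through CIP priorities.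

Step 4
Reactants: 5 (R)-5-isopropyl-2-methylcyclopent-1-ene-1-carbaldehyde; 6 2-(trifluoromethyl)benzenesulfonohydrazide
Product: 7 (E)-sulfonylhydrazone of 5
Conditions: MeOH, rt
Reagents that add atoms: 2-(trifluoromethyl)benzenesulfonohydrazide (6), NNS(=O)(=O)c1ccccc1C(F)(F)F
Why: Simple hydrazone condensation installs the carbene precursor (Bamford–Stevens type), and the electron-poor arylsulfonyl group lets the salt lose sulfinate at or below 40 °C.

Step 5
Reactants: 7 (E)-sulfonylhydrazone of 5; 8 3-methylfuran
Product: 11 7α,10α-epoxydauca-5,8-diene (oxa-bridged hydroazulene), via diazoalkene 9 (not isolated), via endo-cyclopropane 10 (not isolated)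
Conditions: NaH, Rh2(OAc)4 (2 mol %), 3-methylfuran (10 equiv), CH2Cl2, 0 to 40 °C
Reagents that add atoms: 3-methylfuran (8), Cc1ccoc1
Why: Proposed new method: NaH removes the N–H of 7 and loss of sulfinate gives 9; Rh2(OAc)4 expels N2 and passes the acceptor-free cyclopentenylcarbene (C6) to the C2=C3 bond of 3-methylfuran (C7=C8) to give the endo adduct 10, a cis-divinylcyclopropane that undergoes a [3,3] shift in which the strained C6–C8 bond breaks and C10–C1 forms. The closest known reaction types are the tandem cyclopropanation/Cope (formal [4+3]) reaction of rhodium vinylcarbenes from vinyldiazoacetates with furans, and the metal-catalysed transfer of donor-type vinylcarbenes from enal sulfonylhydrazones to 1,3-dienes; untested is the pairing of an ester-free, fully substituted cyclopentenylcarbene with a furan. Ring B closes by a two-bond annulation, C6–C7 in a concerted asynchronous [2+1] addition and C10–C1 in a suprafacial/suprafacial sigmatropic shift through the boat transition state (the only one open to a cis-divinylcyclopropane), driven by release of three-ring strain, while the C7–O–C10 bridge is only the furan oxygen carried along. C6 of 10 is set by approach of the furan to the carbene face anti to the C4 isopropyl group with rhodium s-trans to C1, and C7 and C8 by syn addition in the endo orientation; the boat shift relays this so that C10 bonds to C1 anti to the isopropyl group (C15 goes α), and because the ring oxygen on C10 and C15 on C1 are both the Z substituents of the two alkene termini they must end cis, which is the target relation, with C7 cis-bridged to C10 by necessity. The step needs reaction at the carbene carbon and not at its vinylogous end (secured by the fully substituted C1), attack on the furan carbon next to the methyl group (the most nucleophilic position of 3-methylfuran, which also puts the developing cation on the methyl-bearing carbon), and endo addition (the usual syn preference of hydrogen-bearing donor carbenes; only the endo adduct can rearrange). Slow release of 9 in excess furan is meant to outrun its electrocyclisation to a pyrazole and carbene dimerisation.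

Step 6
Reactants: 11 7α,10α-epoxydauca-5,8-diene
Product: 13 dauca-5,8-dien-10α-ol, via dilithium pentadienyl alkoxide 12 (not isolated)
Conditions: Li, NH3(l)/THF, t-BuOH, −78 °C; then NH4Cl
Reagents that add atoms: none
Why: Dissolving-metal (Birch-type) hydrogenolysis of an allylic ether, in which the homoconjugated diene accepts an electron, the doubly allylic C7–O bond breaks in preference to the singly allylic C10–O bond because it leads to the pentadienyl system 12, and kinetic protonation of a pentadienyl anion at its central carbon (C7) restores the skipped diene without touching C10–O, C1 or C4.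

Step 7
Reactants: 13 dauca-5,8-dien-10α-ol; 14 4-methoxybenzoyl chloride
Product: 15 dauca-5,8-dien-10α-yl 4-methoxybenzoate
Conditions: Et3N, DMAP (cat.), CH2Cl2, 0 °C to rt
Reagents that add atoms: 4-methoxybenzoyl chloride (14), COc1ccc(cc1)C(Cl)=O
Why: DMAP-catalysed acylation of the only hydroxyl group, with retention at C10 because the C10–O bond is not involved.

Step 8
Reactants: 15 dauca-5,8-dien-10α-yl 4-methoxybenzoate
Product: 17 5α-hydroxy-6β-iododauc-8-en-10α-yl 4-methoxybenzoate, via dioxanylium ion 16 (not isolated)
Conditions: NIS, MeCN/H2O (10:1), −20 to 0 °C, dark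
Reagents that add atoms: N-iodosuccinimide, O=C1CCC(=O)N1I; water, O
Why: Iodonium-induced neighbouring-group participation (intramolecular Woodward–Prévost-type iodo-acyloxylation, the ester analogue of the iodocarbonate route to syn-1,3-diols), in which iodine picks C5=C6 because C8=C9 is deactivated by the allylic acyloxy group (as in geranyl acetate) and adds from the convex β face, the axial C10 anisoate carbonyl opens the iodonium ion at tertiary C5 from the α face (6-exo) to give 16, and water cleaves 16 through its orthoacid to the less crowded secondary ester, so that C5–OH ends cis to C10–O, C15 and the isopropyl group.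

Step 9
Reactants: 17 5α-hydroxy-6β-iododauc-8-en-10α-yl 4-methoxybenzoate
Product: 18 5α-hydroxydauc-8-en-10α-yl 4-methoxybenzoate (target)
Conditions: Bu3SnH, AIBN (cat.), toluene, 80 °C
Reagents that add atoms: none
Why: Radical-chain hydrodehalogenation with tin hydride removes the helper iodine; C6 becomes CH2, so no stereocentre is affected, and the tertiary alcohol, the allylic ester and the trisubstituted alkene are inert to stannyl radicals.

Compound list
1 | (S)-(−)-limonene | CC1=CC[C@H](CC1)C(C)=C | starting material
2 | (S)-4-isopropyl-1-methylcyclohex-1-ene | CC1=CC[C@H](CC1)C(C)C | intermediate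
3 | ozonide of 2: 4-isopropyl-1-methyl-7,8,9-trioxabicyclo[4.2.1]nonane (C4 as in 2, both bridge orientations) | CC12CC[C@H](C(C)C)CC(OO1)O2 | intermediate
4 | (S)-3-isopropyl-6-oxoheptanal | O=CC[C@H](CCC(C)=O)C(C)C | intermediate
5 | (R)-5-isopropyl-2-methylcyclopent-1-ene-1-carbaldehyde | CC1=C(C=O)[C@@H](C(C)C)CC1 | intermediate
6 | 2-(trifluoromethyl)benzenesulfonohydrazide | NNS(=O)(=O)c1ccccc1C(F)(F)F | starting material
7 | (E)-N'-{[(R)-5-isopropyl-2-methylcyclopent-1-en-1-yl]methylidene}-2-(trifluoromethyl)benzenesulfonohydrazide | CC1=C(/C=N/NS(=O)(=O)c2ccccc2C(F)(F)F)[C@@H](C(C)C)CC1 | intermediate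
8 | 3-methylfuran | Cc1ccoc1 | starting material
9 | (R)-1-(diazomethyl)-5-isopropyl-2-methylcyclopent-1-ene | CC1=C(C=[N+]=[N-])[C@@H](C(C)C)CC1 | intermediate
10 | endo-6-[(R)-5-isopropyl-2-methylcyclopent-1-en-1-yl]-5-methyl-2-oxabicyclo[3.1.0]hex-3-ene (cyclopentenyl on the same cyclopropane face as the dihydrofuran ring) | CC1=C([C@@H]2[C@@H]3OC=C[C@]23C)[C@@H](C(C)C)CC1 | intermediate
11 | 7α,10α-epoxydauca-5,8-diene (oxygen bridge on the face of C15; isopropyl cis to C15 on ring A) | O1[C@H]2C=C(C)[C@@H]1C=C3[C@@H](C(C)C)CC[C@]23C | intermediate
12 | dilithium salt: C10 alkoxide with pentadienyl anion over C5–C9 (one resonance form drawn) | [Li+].[Li+].[O-][C@H]1C=C(C)[CH-]C=C2[C@@H](C(C)C)CC[C@]12C | intermediate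
13 | dauca-5,8-dien-10α-ol (OH cis to C15) | O[C@H]1C=C(C)CC=C2[C@@H](C(C)C)CC[C@]12C | intermediate
14 | 4-methoxybenzoyl chloride | COc1ccc(cc1)C(Cl)=O | starting material
15 | dauca-5,8-dien-10α-yl 4-methoxybenzoate | COc1ccc(C(=O)O[C@H]2C=C(C)CC=C3[C@@H](C(C)C)CC[C@]23C)cc1 | intermediate
16 | 2-(4-methoxyphenyl)-1,3-dioxan-2-ylium ion bridging O-10 and O-5 on the α face, 6β-iodo, succinimide anion as counter-ion | O1[C@H]2C=C(C)C[C@H](I)[C@]3([O+]=C1c1ccc(OC)cc1)[C@@H](C(C)C)CC[C@]23C.O=C1CCC(=O)[N-]1 | intermediate
17 | 5α-hydroxy-6β-iododauc-8-en-10α-yl 4-methoxybenzoate | COc1ccc(C(=O)O[C@H]2C=C(C)C[C@H](I)[C@]3(O)[C@@H](C(C)C)CC[C@]23C)cc1 | intermediate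
18 | (1R,3aR,4S,8aS)-8a-hydroxy-3a,6-dimethyl-1-(propan-2-yl)-1,2,3,3a,4,7,8,8a-octahydroazulen-4-yl 4-methoxybenzoate | COc1ccc(C(=O)O[C@H]2C=C(C)CC[C@]3(O)[C@@H](C(C)C)CC[C@]23C)cc1 | target

Total steps: 9. Longest linear sequence: 9 (1 to 18).

Steps most likely to fail

1. Step 5.
What may go wrong:
- The diazoalkene may electrocyclise to a pyrazole.
- The carbene may dimerise or undergo a 1,4-hydrogen shift.
- Attack may occur at the unsubstituted α-position of the furan.
- Addition may be exo, or the furan adduct may unravel.
- Facial selectivity may be poor if the s-cis carbene competes.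

Fallback (known reactions only; sets out from 5, returns at 13): the same strain-release Cope shift is reached through a stepwise-built cyclopropane and a ketene terminus (tandem Wolff/Cope rearrangement). Still–Gennari olefination of 5 with methyl 2-[bis(2,2,2-trifluoroethoxy)phosphoryl]propanoate (KN(SiMe3)2, 18-crown-6, THF, −78 °C) would give the (Z)-dienoate F1. Reduction with i-Bu2AlH would give the (Z)-allylic alcohol F2. Charette cyclopropanation (Et2Zn, CH2I2, (4R,5R)-2-butyl-N,N,N',N'-tetramethyl-1,3,2-dioxaborolane-4,5-dicarboxamide) would give the cis-cyclopropylmethanol F3, with reagent control setting C6 and C8. TEMPO/PhI(OAc)2 in aqueous MeCN would give the cyclopropanecarboxylic acid F4, 1-chloro-N,N,2-trimethylpropenylamine the acid chloride F5, and CH2N2 the diazoketone F6. AgO2CPh/Et3N with sonication would trigger the Wolff rearrangement to the ketene F7. Its sp terminus carries no Z substituent, so it should undergo the Cope shift at once to dauca-5,8-dien-10-one F8. Luche reduction (NaBH4, CeCl3·7H2O, MeOH) from the convex face, anti to the axial C15 methyl group, would then give 13.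

2. Step 6.
What may go wrong:
- The C10–O bond may be cleaved instead of C7–O.
- The pentadienyl anion may be protonated at a terminus, which would bring the diene into conjugation and open the way to over-reduction.

Fallback (sets out from 11, returns at 13): change from electron transfer to Lewis-acid-assisted, oxygen-directed hydride delivery. AlH2Cl (from LiAlH4 and AlCl3, Et2O, 0 °C) would bind the bridge oxygen. The doubly allylic C7–O bond would ionise, and hydride would pass from the same aluminium centre to C7, the carbon next to the departing oxygen, so the remote cation termini C5 and C9 are not served. Aqueous work-up would free 13, and no new isolable compound is made.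

3. Step 8.
What may go wrong:
- Iodonium formation may occur at C8=C9.
- The C5 cation may lose a proton instead of being captured.
- The allylic ester may ionise.
- The acyl group may stay on the tertiary oxygen.

Fallback (sets out from 13, returns at 18): a temporary carbonate replaces the anisoate as the oxygen carrier (iodocarbonate cyclisation). Treatment of 13 with n-BuLi and Boc2O would give the tert-butyl carbonate F9. IBr (toluene, −80 °C) would give the iodo cyclic carbonate F10, and Bu3SnH/AIBN the cyclic carbonate F11. K2CO3/MeOH would give dauc-8-ene-5α,10α-diol F12. Selective acylation of its secondary allylic hydroxyl group with 14 (Et3N, DMAP) would give 18.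

Further compounds
F1 | step 5 | methyl (Z)-3-[(5R)-5-isopropyl-2-methylcyclopent-1-en-1-yl]-2-methylprop-2-enoate | COC(=O)/C(C)=C\C1=C(C)CC[C@@H]1C(C)C
F2 | step 5 | (Z)-3-[(5R)-5-isopropyl-2-methylcyclopent-1-en-1-yl]-2-methylprop-2-en-1-ol | OC/C(C)=C\C1=C(C)CC[C@@H]1C(C)C
F3 | step 5 | {2-[(5R)-5-isopropyl-2-methylcyclopent-1-en-1-yl]-1-methylcyclopropyl}methanol, CH2OH and cyclopentenyl cis | OC[C@@]1(C)C[C@H]1C1=C(C)CC[C@@H]1C(C)C
F4 | step 5 | corresponding cis-cyclopropanecarboxylic acid | OC(=O)[C@@]1(C)C[C@H]1C1=C(C)CC[C@@H]1C(C)C
F5 | step 5 | corresponding acid chloride | ClC(=O)[C@@]1(C)C[C@H]1C1=C(C)CC[C@@H]1C(C)C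
F6 | step 5 | corresponding diazomethyl ketone | [N-]=[N+]=CC(=O)[C@@]1(C)C[C@H]1C1=C(C)CC[C@@H]1C(C)C
F7 | step 5 | cis-(2-cyclopentenyl-1-methylcyclopropyl)ketene | O=C=C[C@@]1(C)C[C@H]1C1=C(C)CC[C@@H]1C(C)C
F8 | step 5 | dauca-5,8-dien-10-one | O=C1C=C(C)CC=C2[C@@H](C(C)C)CC[C@]12C
F0 | step 6 | none | none
F9 | step 8 | tert-butyl dauca-5,8-dien-10α-yl carbonate | CC(C)(C)OC(=O)O[C@H]1C=C(C)CC=C2[C@@H](C(C)C)CC[C@]12C
F10 | step 8 | 6β-iododauc-8-ene-5α,10α-diyl carbonate | O=C1O[C@H]2C=C(C)C[C@H](I)[C@]3(O1)[C@@H](C(C)C)CC[C@]23C
F11 | step 8 | dauc-8-ene-5α,10α-diyl carbonate | O=C1O[C@H]2C=C(C)CC[C@]3(O1)[C@@H](C(C)C)CC[C@]23C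
F12 | step 8 | dauc-8-ene-5α,10α-diol | O[C@H]1C=C(C)CC[C@]2(O)[C@@H](C(C)C)CC[C@]12C
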